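The runs were generated by integration for an exercise, and the scatter is random.

If the midnight flask, the one asked about, differed from the autumn run in free catalyst loading and in nothing else, I could read one run through the other. So I kept the books of the starting material, the limiting reagent, on one clock.

| flask | starting material | partner | free catalyst | remark | time |
|---|---|---|---|---|---|
| midnight | 0.020 M | 4 equiv | 0.05 mol% | the very flask that is asked about, followed so far |  |
| autumn | 0.020 M | 4 equiv | 0.1 mol% | run made earlier |  |
| flask | 0.020 M | 4.00 equiv | 0.05 mol% |  | 1.0 h |

- midnight (time / min: starting material / %, product / %): 1.50: 95.4, 4.9; 5.00: 82.7, 16.7; 8.00: 73.6, 25.6; 12.0: 62.0, 37.6; 20.0: 43.2, 56.9; 25.0: 32.7, 66.5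
- autumn (time / min: starting material / %, product / %): 8.00: 51.6, 48.0; 15.0: 25.8, 74.7; 20.0: 12.5, 86.8; 30.0: 3.2, 97.5; 40.0: 0.4, 99.9

(each reading ± 0.5 percentage points)

- the numbers in the tables scatter by 0.5 percentage points (one standard deviation)
- the earlier runs do not show how much of partner is bound; that part of a forecast is a guess

* part of the starting material that has reacted at 1.0 h
* share of the unused partner that is free and not bound as idle adduct, at 1.0 h

1. Charge: [starting material] was 0.020 M, with 4.00 equiv of partner.
2. Test of the clock: the autumn run left 51.6 % of starting material at 8.00 min. The midnight run, at half the loading, should match that at 16.0 min. The mean of its readings on either side, at 12.0 min and 20.0 min, was 52.6 %, and a reading scatters by 0.5 percentage points.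
3. Clock: for the midnight flask at 1.0 h I got 30.0 min, the equivalent time, meaning elapsed time multiplied by a flask's loading and divided by the autumn loading.
4. Entries: at 30.0 min the autumn run showed 3.2 % starting material and 97.5 % product. Together that is 100.7 %, so the books closed within the scatter of the two readings.
5. Balance: I therefore put 96.8 % reacted. The runs did not show how much partner was bound, so I had no figure of my own for the free share.

The forecast gave 96.8 % and >99.9 %, the second "whatever the binding constant".

    partner + free catalyst ⇌ catalyst intermediate A (K = 30.0 M⁻¹, k = 1700 M⁻¹ min⁻¹)
    catalyst intermediate A ⇌ released group + catalyst intermediate B (K = 0.0130 M, k = 500 min⁻¹)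
    starting material + catalyst intermediate B ⇌ catalyst intermediate C (K = 55.0 M⁻¹, k = 2.70 × 10⁵ M⁻¹ min⁻¹)
    catalyst intermediate C → free catalyst + product (k = 500 min⁻¹)
    partner + released group ⇌ idle adduct, settled at all times (K = 4.20 M⁻¹)

The midnight flask gave 97.0 % reacted and 93.8 % of the unused partner free. At 1.00 h it held 0.00374 M of idle adduct, far more than the 1.00 × 10⁻⁵ M of catalyst charged. Its equivalent time of 30.0 min had pointed to 3.2 % of starting material left, and the flask held 3.00 %. A neighbour flask at 0.02 mol% of free catalyst had an equivalent time of 12.0 min. The midnight run reached that point at 24.0 min, before its reading of 32.7 % at 25.0 min, and at 1.00 h the neighbour held 35.2 % of starting material.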